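**Plan**

1. Retrosynthesis: the ring A ketone is traced back to its dioxolane. The diaryl ether C–O bond of the seven-membered dioxepinone ring and then the depside ester C–O bond are cut, giving ring A acid 17 and ring B bromo diol 11. In 11 the benzylic CH2–spiro carbon bond, the aryl–C(=O) bond and the lactone O–C(=O) bond are cut, giving the symmetric bis-carbonate 3 and lactone 8.
2. Enabling feature: on ring B the free phenol oxygen, the ring carbon bearing the lactone carbonyl and the ring carbon bearing the benzylic CH2 are three neighbours (a 2-hydroxy-6-alkylbenzoate). The phenol oxygen can therefore hold the carbonyl carbon as a tert-butyl carbonate and pass it to the ring carbon by an anionic 1,3 O→C shift, and the ester so formed acidifies the neighbouring methyl for addition to a lactone.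
3. Forward order: orcinol to bis-carbonate 3; (R)-2-methyloxirane to lactone 8; one-flask union of 3 and 8 closing the lactone ring and the spiro oxane ring (11); ring A acid 17 from methyl orsellinate; depside ester 18; seven-membered ring by intramolecular Ullmann etherification (19); ketone release (20).
4. Stereochemistry: the methyl-bearing carbon (R) comes from (R)-2-methyloxirane; the spiro carbon (S) is set in the key step by acid equilibration to the anomerically stabilised isomer.

Key step: step 5

Remark: the spiro acyl ketal of the target is taken to be the thermodynamically preferred isomer (acyloxy oxygen axial on the oxane, methyl equatorial), which matches the given descriptors (spiro carbon S, methyl carbon R).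

**Route**

Step 1
Reactants: 1 orcinol (5-methylbenzene-1,3-diol)
Product: 2 4,6-dibromo-5-methylbenzene-1,3-diol
Conditions: NBS (2.0 equiv), MeCN, −20 °C → rt
Reagents that add atoms: N-bromosuccinimide, O=C1CCC(=O)N1Br
Why: Electrophilic aromatic bromination of a resorcinol goes first to the two carbons that are para to one hydroxyl and ortho to the other (here the two carbons flanking the methyl), so the carbon between the hydroxyls stays free.

Step 2
Reactants: 2 4,6-dibromo-5-methylbenzene-1,3-diol
Product: 3 4,6-dibromo-5-methyl-1,3-phenylene bis(tert-butyl carbonate)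
Conditions: Boc2O (2.3 equiv), DMAP (0.1 equiv), Et3N, CH2Cl2, rt
Reagents that add atoms: di-tert-butyl dicarbonate, CC(C)(C)OC(=O)OC(=O)OC(C)(C)C
Why: DMAP-catalysed O-acylation of both phenols gives the symmetric bis-carbonate that carries the future carboxyl carbon on oxygen.

Step 3
Reactants: 4 (R)-2-methyloxirane; 5 but-3-en-1-ylmagnesium bromide
Product: 6 (R)-hept-6-en-2-ol
Conditions: CuI (10 mol %), THF, −40 → 0 °C; 1 M HCl
Reagents that add atoms: none
Why: Copper-catalysed SN2 opening of the epoxide by the Grignard reagent takes place at the unsubstituted carbon, so the stereocentre of 4 is not touched.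

Step 4
Reactants: 6 (R)-hept-6-en-2-ol
Product: 8 (R)-6-methyloxan-2-one, via lactol 7 (not isolated)
Conditions: O3, CH2Cl2, −78 °C; PPh3, → rt; then PhI(OAc)2 (1.2 equiv), TEMPO (10 mol %), CH2Cl2, rt
Reagents that add atoms: ozone, [O-][O+]=O
Why: Ozonolysis gives the 5-hydroxy aldehyde, which closes to lactol 7, and TEMPO-catalysed oxidation of the lactol gives the lactone without involving the stereocentre.

Step 5
Reactants: 3 4,6-dibromo-5-methyl-1,3-phenylene bis(tert-butyl carbonate); 8 (R)-6-methyloxan-2-one
Product: 11 (3S,6'R)-5-bromo-6,8-dihydroxy-6'-methylspiro[isochromane-3,2'-oxan]-1-one, via lithium phenolate ester 9 (not isolated), via hydroxy keto ester 10 (not isolated)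
Conditions: t-BuLi (2.0 equiv), THF, −100 → −78 °C; LiN(i-Pr)2 (2.2 equiv), −78 °C; 8 (1.5 equiv), −78 → −20 °C; AcOH; evaporate; TFA/CH2Cl2 (1:1), 0 °C → rt
Reagents that add atoms: none
Why: Bromine–lithium exchange at one of the two equivalent C–Br bonds of 3 gives an aryllithium next to a carbonate oxygen, a 1,3 O→C shift of the tert-butoxycarbonyl group forms the aryl–carbonyl bond and frees the phenolate (9), and the new ester makes the flanking methyl acidic, so that the lithium amide gives a benzylic anion that adds to the carbonyl of 8 and forms the benzylic CH2–C bond (10 after protonation). TFA then removes the tert-butyl ester and the remaining tert-butyl carbonate, and the δ-hydroxy keto acid closes twice with loss of water. The closest known reaction types are the halogen–metal-exchange-triggered anionic ortho-Fries rearrangement of aryl carbonates and carbamates and the addition of laterally lithiated o-toluates to lactones, run here in one flask. The oxane ring closes by 6-exo-trig attack of the secondary hydroxyl on the ketone, and the lactone ring by 6-exo-trig attack of the carboxyl oxygen on the cyclic oxocarbenium carbon. The spiro carbon is set under thermodynamic control in acid, where the isomer with the acyloxy oxygen axial on the oxane (anomeric effect) and the methyl equatorial, which is the (S) centre, is favoured, while the (R) methyl carbon comes unchanged from 8. The step needs a single exchange and a single site of carbonyl delivery, which are secured by the mirror symmetry of 3 and by the electron-rich phenolate formed after the first shift, and the tert-butyl ester keeps the benzylic anion from condensing with a second molecule.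

Step 6
Reactants: 12 methyl orsellinate (methyl 2,4-dihydroxy-6-methylbenzoate)
Product: 13 methyl 2-hydroxy-4-methoxy-6-methylbenzoate
Conditions: MeI (1.1 equiv), K2CO3 (1.1 equiv), acetone, reflux
Reagents that add atoms: iodomethane, CI
Why: Williamson etherification is selective for the 4-hydroxyl because the 2-hydroxyl is held in a hydrogen bond to the ester carbonyl.

Step 7
Reactants: 13 methyl 2-hydroxy-4-methoxy-6-methylbenzoate; 14 N-methoxy-N-methylhexanamide
Product: 15 methyl 2-hydroxy-4-methoxy-6-(2-oxoheptyl)benzoate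
Conditions: LiN(i-Pr)2 (2.1 equiv), THF, −78 °C; 14 (1.1 equiv), −78 → −30 °C; 1 M HCl, 0 °C
Reagents that add atoms: none
Why: Lateral lithiation of the o-toluate (as its phenolate–benzyl dianion) and acylation by the Weinreb amide gives the benzyl ketone, since the chelated tetrahedral adduct holds until the acid quench and prevents a second addition.

Step 8
Reactants: 15 methyl 2-hydroxy-4-methoxy-6-(2-oxoheptyl)benzoate
Product: 16 methyl 2-hydroxy-4-methoxy-6-[(2-pentyl-1,3-dioxolan-2-yl)methyl]benzoate
Conditions: (TMSOCH2)2 (1.5 equiv), TMSOTf (5 mol %), CH2Cl2, −78 → −20 °C; pyridine; aq NaHCO3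
Reagents that add atoms: 1,2-bis(trimethylsilyloxy)ethane, C[Si](C)(C)OCCO[Si](C)(C)C
Why: Silyl-triflate-catalysed ketalisation at low temperature masks the ketone without the acid and heat that would close the keto ester to an isocoumarin.

Step 9
Reactants: 16 methyl 2-hydroxy-4-methoxy-6-[(2-pentyl-1,3-dioxolan-2-yl)methyl]benzoate
Product: 17 2-hydroxy-4-methoxy-6-[(2-pentyl-1,3-dioxolan-2-yl)methyl]benzoic acid
Conditions: KOH (10 equiv), EtOH/H2O (3:1), 80 °C; 1 M HCl to pH 4, 0 °C
Reagents that add atoms: potassium hydroxide, [K+].[OH-]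
Why: Saponification of the hindered salicylate ester is carried out in hot alkali, which the dioxolane tolerates.

Step 10
Reactants: 11 (3S,6'R)-5-bromo-6,8-dihydroxy-6'-methylspiro[isochromane-3,2'-oxan]-1-one; 17 2-hydroxy-4-methoxy-6-[(2-pentyl-1,3-dioxolan-2-yl)methyl]benzoic acid
Product: 18 (3S,6'R)-5-bromo-8-hydroxy-6'-methyl-1-oxospiro[isochromane-3,2'-oxan]-6-yl 2-hydroxy-4-methoxy-6-[(2-pentyl-1,3-dioxolan-2-yl)methyl]benzoate
Conditions: DCC (1.2 equiv), DMAP (0.1 equiv), CH2Cl2, 0 °C → rt
Reagents that add atoms: none
Why: Steglich esterification acylates the C6 hydroxyl of 11 (para to the lactone carbonyl), because the C8 hydroxyl of 11 and the phenol of 17 are each locked in a hydrogen bond to a neighbouring carbonyl.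

Step 11
Reactants: 18 the bromo depside
Product: 19 depsidone ethylene ketal (dibenzo[b,e][1,4]dioxepin-11-one; ring A with methoxy and (2-pentyl-1,3-dioxolan-2-yl)methyl; ring B with hydroxyl and the fused spiro lactone; spiro carbon S; methyl carbon R)
Conditions: CuI (0.3 equiv), N,N-dimethylglycine (0.6 equiv), Cs2CO3 (2.5 equiv), 1,4-dioxane (0.005 M), 95 °C
Reagents that add atoms: none
Why: Intramolecular Ullmann diaryl ether synthesis closes the seven-membered ring, since only the ring A phenolate oxygen can reach the C–Br carbon that sits ortho to the depside oxygen.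

Step 12
Reactants: 19 depsidone ethylene ketal
Product: 20 target depsidone (ring A with methoxy and 2-oxoheptyl; ring B with hydroxyl and the fused spiro lactone; spiro carbon S; methyl carbon R)
Conditions: PPTS (0.3 equiv), acetone/H2O (10:1), 45 °C
Reagents that add atoms: water, O
Why: Mild acid hydrolysis removes the dioxolane, while the spiro acyl ketal, whose acyloxy oxygen is a poor donor, ionises more slowly and in any case returns to the same thermodynamically preferred isomer.

**Compound list**

1 | orcinol (5-methylbenzene-1,3-diol) | Cc1cc(O)cc(O)c1 | starting material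
2 | 4,6-dibromo-5-methylbenzene-1,3-diol | Cc1c(Br)c(O)cc(O)c1Br | intermediate
3 | 4,6-dibromo-5-methyl-1,3-phenylene bis(tert-butyl carbonate) | Cc1c(Br)c(OC(=O)OC(C)(C)C)cc(OC(=O)OC(C)(C)C)c1Br | intermediate
4 | (R)-2-methyloxirane | C[C@@H]1CO1 | starting material
5 | but-3-en-1-ylmagnesium bromide | C=CCC[Mg]Br | starting material
6 | (R)-hept-6-en-2-ol | C[C@@H](O)CCCC=C | intermediate
7 | (6R)-6-methyloxan-2-ol (lactol, anomeric mixture) | C[C@@H]1CCCC(O)O1 | intermediate
8 | (R)-6-methyloxan-2-one | C[C@@H]1CCCC(=O)O1 | intermediate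
9 | lithium 4-bromo-2-(tert-butoxycarbonyl)-5-[(tert-butoxycarbonyl)oxy]-3-methylphenolate | [Li+].Cc1c(Br)c(OC(=O)OC(C)(C)C)cc([O-])c1C(=O)OC(C)(C)C | intermediate
10 | tert-butyl 3-bromo-4-[(tert-butoxycarbonyl)oxy]-6-hydroxy-2-[(6R)-6-hydroxy-2-oxoheptyl]benzoate | C[C@@H](O)CCCC(=O)Cc1c(Br)c(OC(=O)OC(C)(C)C)cc(O)c1C(=O)OC(C)(C)C | intermediate
11 | (3S,6'R)-5-bromo-6,8-dihydroxy-6'-methylspiro[isochromane-3,2'-oxan]-1-one | Oc1cc(O)c2c(c1Br)C[C@]1(CCC[C@@H](C)O1)OC2=O | intermediate
12 | methyl orsellinate (methyl 2,4-dihydroxy-6-methylbenzoate) | COC(=O)c1c(C)cc(O)cc1O | starting material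
13 | methyl 2-hydroxy-4-methoxy-6-methylbenzoate | COC(=O)c1c(C)cc(OC)cc1O | intermediate
14 | N-methoxy-N-methylhexanamide | CCCCCC(=O)N(C)OC | starting material
15 | methyl 2-hydroxy-4-methoxy-6-(2-oxoheptyl)benzoate | CCCCCC(=O)Cc1cc(OC)cc(O)c1C(=O)OC | intermediate
16 | methyl 2-hydroxy-4-methoxy-6-[(2-pentyl-1,3-dioxolan-2-yl)methyl]benzoate | CCCCCC1(Cc2cc(OC)cc(O)c2C(=O)OC)OCCO1 | intermediate
17 | 2-hydroxy-4-methoxy-6-[(2-pentyl-1,3-dioxolan-2-yl)methyl]benzoic acid | CCCCCC1(Cc2cc(OC)cc(O)c2C(=O)O)OCCO1 | intermediate
18 | (3S,6'R)-5-bromo-8-hydroxy-6'-methyl-1-oxospiro[isochromane-3,2'-oxan]-6-yl 2-hydroxy-4-methoxy-6-[(2-pentyl-1,3-dioxolan-2-yl)methyl]benzoate | CCCCCC1(Cc2cc(OC)cc(O)c2C(=O)Oc2cc(O)c3c(c2Br)C[C@]2(CCC[C@@H](C)O2)OC3=O)OCCO1 | intermediate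
19 | depsidone ethylene ketal (spiro carbon S, methyl carbon R) | CCCCCC1(Cc2cc(OC)cc3c2C(=O)Oc2cc(O)c4c(c2O3)C[C@]2(CCC[C@@H](C)O2)OC4=O)OCCO1 | intermediate
20 | target depsidone CNP0301127.1 (spiro carbon S, methyl carbon R) | CCCCCC(=O)Cc1cc(OC)cc2c1C(=O)Oc1cc(O)c3c(c1O2)C[C@]1(CCC[C@@H](C)O1)OC3=O | target

**Step count and risks**

Total step count: 12. Longest linear sequence: 7 steps (steps 6 to 12, from 12 to 20).

Steps most likely to fail:

Step 5. The benzylic deprotonation of the phenolate-bearing ester may be slow, the lactone may be enolised instead of attacked, a second bromine–lithium exchange may occur, or the open keto acid may dehydrate to an isocoumarin in acid. The fallback separates the events and caps the phenol. It sets out from 3: exchange and shift alone (t-BuLi, THF, −100 °C, then aqueous NH4Cl) give tert-butyl 3-bromo-4-[(tert-butoxycarbonyl)oxy]-6-hydroxy-2-methylbenzoate F1. NaH and MOMCl in DMF give tert-butyl 3-bromo-4-[(tert-butoxycarbonyl)oxy]-6-(methoxymethoxy)-2-methylbenzoate F2. LiN(i-Pr)2 (1.1 equiv) at −78 °C and then 8 give tert-butyl 3-bromo-4-[(tert-butoxycarbonyl)oxy]-2-[(6R)-6-hydroxy-2-oxoheptyl]-6-(methoxymethoxy)benzoate F3. TFA/CH2Cl2 then removes the tert-butyl ester, the carbonate and the methoxymethyl group and closes the spiro lactone, so the route is rejoined at 11.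

Step 11. Base-induced acyl migration or cleavage of the depside ester may outrun a slow oxidative addition at the hindered, electron-rich C–Br bond. The fallback replaces the hot carbonate etherification by an oxidative C–O coupling at room temperature. It sets out from 18: Miyaura borylation (bis(pinacolato)diboron, Pd(dppf)Cl2, KOAc, dioxane, 80 °C) gives (3S,6'R)-8-hydroxy-6'-methyl-1-oxo-5-(4,4,5,5-tetramethyl-1,3,2-dioxaborolan-2-yl)spiro[isochromane-3,2'-oxan]-6-yl 2-hydroxy-4-methoxy-6-[(2-pentyl-1,3-dioxolan-2-yl)methyl]benzoate F4. Intramolecular Chan–Lam coupling (Cu(OAc)2, pyridine, 4 Å molecular sieves, CH2Cl2, air, rt) closes the seven-membered ring, so the route is rejoined at 19.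

Step 7. Dianion formation may be incomplete, the benzylic anion may condense with the ester of a second molecule, or the keto ester may close to the isocoumarin on work-up. The fallback uses the fully O-methylated toluate and restores the phenol afterwards. It sets out from 12: Me2SO4 and K2CO3 in acetone give methyl 2,4-dimethoxy-6-methylbenzoate F5. LiN(i-Pr)2 (1.1 equiv) at −78 °C and then 14 give methyl 2,4-dimethoxy-6-(2-oxoheptyl)benzoate F6. BCl3 (CH2Cl2, −78 → 0 °C) cleaves only the methoxy group ortho to the ester through chelation, so the route is rejoined at 15.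

Further compounds
F1 | step 5 | tert-butyl 3-bromo-4-[(tert-butoxycarbonyl)oxy]-6-hydroxy-2-methylbenzoate | Cc1c(Br)c(OC(=O)OC(C)(C)C)cc(O)c1C(=O)OC(C)(C)C
F2 | step 5 | tert-butyl 3-bromo-4-[(tert-butoxycarbonyl)oxy]-6-(methoxymethoxy)-2-methylbenzoate | Cc1c(Br)c(OC(=O)OC(C)(C)C)cc(OCOC)c1C(=O)OC(C)(C)C
F3 | step 5 | tert-butyl 3-bromo-4-[(tert-butoxycarbonyl)oxy]-2-[(6R)-6-hydroxy-2-oxoheptyl]-6-(methoxymethoxy)benzoate | C[C@@H](O)CCCC(=O)Cc1c(Br)c(OC(=O)OC(C)(C)C)cc(OCOC)c1C(=O)OC(C)(C)C
F4 | step 11 | (3S,6'R)-8-hydroxy-6'-methyl-1-oxo-5-(4,4,5,5-tetramethyl-1,3,2-dioxaborolan-2-yl)spiro[isochromane-3,2'-oxan]-6-yl 2-hydroxy-4-methoxy-6-[(2-pentyl-1,3-dioxolan-2-yl)methyl]benzoate | CCCCCC1(Cc2cc(OC)cc(O)c2C(=O)Oc2cc(O)c3c(c2B2OC(C)(C)C(C)(C)O2)C[C@]2(CCC[C@@H](C)O2)OC3=O)OCCO1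
F5 | step 7 | methyl 2,4-dimethoxy-6-methylbenzoate | COC(=O)c1c(C)cc(OC)cc1OC
F6 | step 7 | methyl 2,4-dimethoxy-6-(2-oxoheptyl)benzoate | CCCCCC(=O)Cc1cc(OC)cc(OC)c1C(=O)OC
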